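**Plan**
The retrosynthesis first cuts C5–OCH3 (O-methylation) and C5–allyl (1,2-addition to the C5 carbonyl of a 5,6-o-quinone), then returns the quinone to a C5 phenol on an aromatic ring A.
The dihydrofuran ring (O1, C2, C3, C3a, C7a) is opened at O1–C2 and C3–H. These two bonds are the Markovnikov addition of the C7a phenol across a C2=C3 alkene whose C2 is benzylic to the 3,4-dimethoxyphenyl ring, and this feature makes the key step possible.
The (E)-α-methylstilbene phenol is cut at C3–C3a (Suzuki–Miyaura) into a bromophenol and a (Z)-alkenylboronate made from an aryl propyne.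
Forward: both arenes are bought, the C2–C3–CH3 chain is joined first to the veratryl ring and then to ring A, the dihydrofuran is the only ring formed (step 5), and ring A is dearomatised last.
Stereochemistry: C3 comes from catalyst-controlled protonation and C2 (trans) from substrate control in step 5; C5 comes from a chiral-Lewis-acid-controlled allyl addition in step 8.

Key step: step 5

Assumption: the absolute sense of induction of the chiral Brønsted acid (step 5) and of the chiral Lewis acid (step 8) cannot be derived on paper, so the catalyst antipode that gives the drawn configuration is taken to be fixed by a first screen of both enantiomers.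

Step 1
Reactants: 1 4-hydroxyphenyl benzoate
Product: 2 3-bromo-4-hydroxyphenyl benzoate
Conditions: NBS (1.0 equiv), i-Pr2NH (10 mol %), CH2Cl2, 0 °C
Reagents that add atoms: N-bromosuccinimide, O=C1CCC(=O)N1Br
Why: Electrophilic aromatic bromination: the hydroxyl group is the only strong director, its para position is blocked by the benzoyloxy group, and amine-catalysed NBS bromination of phenols is ortho-selective, so one equivalent should give the mono-ortho bromide.

Step 2
Reactants: 3 4-iodo-1,2-dimethoxybenzene; 4 propyne
Product: 5 1,2-dimethoxy-4-(prop-1-yn-1-yl)benzene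
Conditions: Pd(PPh3)2Cl2 (2 mol %), CuI (4 mol %), Et3N, THF, propyne (balloon), rt
Reagents that add atoms: none
Why: Sonogashira coupling of an electron-rich aryl iodide with a terminal alkyne runs at room temperature under Pd/Cu catalysis and touches neither methoxy group.

Step 3
Reactants: 5 1,2-dimethoxy-4-(prop-1-yn-1-yl)benzene
Product: 6 (Z)-2-[1-(3,4-dimethoxyphenyl)prop-1-en-2-yl]-4,4,5,5-tetramethyl-1,3,2-dioxaborolane (aryl and methyl cis, boron on the methyl-bearing carbon)
Conditions: CuCl (5 mol %), P(p-tol)3 (6 mol %), NaOt-Bu (10 mol %), B2pin2 (1.1 equiv), MeOH (2 equiv), THF, rt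
Reagents that add atoms: bis(pinacolato)diboron, CC1(C)OB(OC1(C)C)B1OC(C)(C)C(C)(C)O1
Why: Copper-catalysed formal hydroboration (syn borylcupration, then protonation of the C–Cu bond with retention) places copper on the aryl-bearing carbon and boron on the methyl-bearing carbon, so a single (Z)-alkenylboronate with aryl and methyl cis should result.

Step 4
Reactants: 2 3-bromo-4-hydroxyphenyl benzoate; 6 (Z)-alkenylboronate
Product: 7 3-[(1E)-1-(3,4-dimethoxyphenyl)prop-1-en-2-yl]-4-hydroxyphenyl benzoate
Conditions: SPhos Pd G3 (2 mol %), KF (3 equiv), THF–H2O (20:1), 40 °C, degassed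
Reagents that add atoms: none
Why: Suzuki–Miyaura coupling proceeds with retention of alkene geometry, so the two aryl rings end up trans ((E)-α-methylstilbene); the free ortho-hydroxyl is tolerated and the fluoride base spares the benzoate.

Step 5
Reactants: 7 3-[(1E)-1-(3,4-dimethoxyphenyl)prop-1-en-2-yl]-4-hydroxyphenyl benzoate
Product: 8 (2R,3R)-2-(3,4-dimethoxyphenyl)-3-methyl-2,3-dihydro-1-benzofuran-5-yl benzoate (trans)
Conditions: confined chiral imidodiphosphorimidate (IDPi) Brønsted acid (5 mol %), CHCl3 (0.02 M), 5 Å MS, 0 °C to rt
Reagents that add atoms: none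
Why: Proposed new method: the confined chiral acid should transfer its proton to C3 of the (E)-alkene, giving a C2 benzylic cation that is stabilised by the para-methoxy group of the veratryl ring and ion-paired with the chiral anion, after which the C7a hydroxyl, hydrogen-bonded to that anion, collapses onto C2 and returns the proton. The closest known reactions are the IDPi-catalysed asymmetric intramolecular hydroalkoxylation of alkenols and the achiral acid-promoted cyclisation of 2-hydroxystilbenes to 2-aryl-2,3-dihydrobenzofurans; their combination on a trisubstituted stilbene with control of two centres has not been shown. The dihydrofuran ring closes in a formally 5-endo-trig mode, which is open here because the oxygen captures a fully formed benzylic cation. C3 is set by catalyst-controlled choice of the alkene face that is protonated, and C2 follows by substrate control, the aryl group settling trans to the C3 methyl group in the kinetically and thermodynamically preferred ring. The step needs protonation at C3 rather than C2: ring A carries its benzoyloxy group meta to the alkene carbon and so offers no para-oxygen donor, whereas the veratryl ring does, and protonation at C2 is reversible and unproductive because closure from the C3 cation would be four-membered; high dilution should hold back intermolecular alkylation.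

Step 6
Reactants: 8 (2R,3R)-2-(3,4-dimethoxyphenyl)-3-methyl-2,3-dihydro-1-benzofuran-5-yl benzoate
Product: 9 (2R,3R)-2-(3,4-dimethoxyphenyl)-3-methyl-2,3-dihydro-1-benzofuran-5-ol
Conditions: K2CO3 (0.3 equiv), MeOH–THF, 0 °C to rt, under Ar
Reagents that add atoms: none
Why: Base-catalysed transesterification (methanolysis) removes the aryl benzoate at room temperature, while the aryl alkyl ethers and the two stereocentres, neither of which carries an acidic hydrogen, are inert.

Step 7
Reactants: 9 (2R,3R)-2-(3,4-dimethoxyphenyl)-3-methyl-2,3-dihydro-1-benzofuran-5-ol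
Product: 10 (2R,3R)-2-(3,4-dimethoxyphenyl)-3-methyl-2,3-dihydro-1-benzofuran-5,6-dione (used at once)
Conditions: IBX (1.1 equiv), DMF, rt, dark
Reagents that add atoms: 2-iodoxybenzoic acid (IBX), O=C1OI(=O)(O)c2ccccc12
Why: IBX oxidation of an electron-rich phenol to the o-quinone delivers oxygen within the aryloxy-iodane to an ortho carbon, here C6 because C4 is shielded by the C3 substituent, which also avoids attack at the para carbon C7a that other oxidants would choose; the neutral conditions spare C3–H, which is vinylogously acidic in the quinone.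

Step 8
Reactants: 10 (2R,3R)-2-(3,4-dimethoxyphenyl)-3-methyl-2,3-dihydro-1-benzofuran-5,6-dione
Product: 12 (2R,3R,5S)-2-(3,4-dimethoxyphenyl)-5-hydroxy-3-methyl-5-(prop-2-en-1-yl)-2,3-dihydro-1-benzofuran-6(5H)-one, via O-tributylstannyl ether 11 (not isolated)
Conditions: Sc(OTf)3 (10 mol %), chiral inda-pybox ligand (12 mol %), allylSnBu3 (1.5 equiv), 4 Å MS, CH2Cl2, −78 to −40 °C; then aq. NaHCO3
Reagents that add atoms: allyltributylstannane, C=CC[Sn](CCCC)(CCCC)CCCC
Why: Proposed new method: the o-quinone should bind the C2-symmetric Sc(III)–pybox complex through both carbonyl oxygens, which activates it and shields one face, and the allylstannane should add in a 1,2 sense to C5=O, the more electrophilic carbonyl because C6=O is a vinylogous ester of O1 and both strongly electrophilic conjugate positions are fully substituted, so that the C5 carbinol centre is set by the catalyst (reagent control, the remote C2/C3 centres exerting little bias) while tin passes to oxygen; the closest known reactions are the Lewis-acid-mediated racemic 1,2-allylation of o-quinones with allylstannanes and the chiral Sc(III)/In(III)–pybox-catalysed enantioselective allylation of chelating 1,2-dicarbonyl compounds such as isatins.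

Step 9
Reactants: 12 (2R,3R,5S)-2-(3,4-dimethoxyphenyl)-5-hydroxy-3-methyl-5-(prop-2-en-1-yl)-2,3-dihydro-1-benzofuran-6(5H)-one
Product: 13 (2R,3R,5S)-2-(3,4-dimethoxyphenyl)-5-methoxy-3-methyl-5-(prop-2-en-1-yl)-2,3-dihydro-1-benzofuran-6(5H)-one (target, CNP0109840.1)
Conditions: MeI (excess), Ag2O, 4 Å MS, CH2Cl2, rt to 35 °C, dark
Reagents that add atoms: iodomethane, CI
Why: Purdie methylation (MeI/Ag2O) alkylates the acidic tertiary α-ketol hydroxyl without generating a free alkoxide, which could trigger an anionic oxy-Cope shift of the allyl group to C3a, and leaves the vinylogous-ester carbonyl and the C5 configuration untouched.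

**Compound list**
1 | 4-hydroxyphenyl benzoate | O=C(Oc1ccc(O)cc1)c1ccccc1 | starting material
2 | 3-bromo-4-hydroxyphenyl benzoate | O=C(Oc1ccc(O)c(Br)c1)c1ccccc1 | intermediate
3 | 4-iodo-1,2-dimethoxybenzene | COc1ccc(I)cc1OC | starting material
4 | propyne | CC#C | starting material
5 | 1,2-dimethoxy-4-(prop-1-yn-1-yl)benzene | CC#Cc1ccc(OC)c(OC)c1 | intermediate
6 | (Z)-2-[1-(3,4-dimethoxyphenyl)prop-1-en-2-yl]-4,4,5,5-tetramethyl-1,3,2-dioxaborolane | C/C(=C\c1ccc(OC)c(OC)c1)B1OC(C)(C)C(C)(C)O1 | intermediate
7 | 3-[(1E)-1-(3,4-dimethoxyphenyl)prop-1-en-2-yl]-4-hydroxyphenyl benzoate | C/C(=C\c1ccc(OC)c(OC)c1)c1cc(OC(=O)c2ccccc2)ccc1O | intermediate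
8 | (2R,3R)-2-(3,4-dimethoxyphenyl)-3-methyl-2,3-dihydro-1-benzofuran-5-yl benzoate | O=C(Oc1cc2c(cc1)O[C@@H](c1ccc(OC)c(OC)c1)[C@@H]2C)c1ccccc1 | intermediate
9 | (2R,3R)-2-(3,4-dimethoxyphenyl)-3-methyl-2,3-dihydro-1-benzofuran-5-ol | Oc1cc2c(cc1)O[C@@H](c1ccc(OC)c(OC)c1)[C@@H]2C | intermediate
10 | (2R,3R)-2-(3,4-dimethoxyphenyl)-3-methyl-2,3-dihydro-1-benzofuran-5,6-dione | O=C1C=C2C(=CC1=O)O[C@@H](c1ccc(OC)c(OC)c1)[C@@H]2C | intermediate
11 | (2R,3R,5S)-2-(3,4-dimethoxyphenyl)-3-methyl-5-(prop-2-en-1-yl)-5-[(tributylstannyl)oxy]-2,3-dihydro-1-benzofuran-6(5H)-one | C=CC[C@]1(O[Sn](CCCC)(CCCC)CCCC)C=C2C(=CC1=O)O[C@@H](c1ccc(OC)c(OC)c1)[C@@H]2C | intermediate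
12 | (2R,3R,5S)-2-(3,4-dimethoxyphenyl)-5-hydroxy-3-methyl-5-(prop-2-en-1-yl)-2,3-dihydro-1-benzofuran-6(5H)-one | C=CC[C@]1(O)C=C2C(=CC1=O)O[C@@H](c1ccc(OC)c(OC)c1)[C@@H]2C | intermediate
13 | (2R,3R,5S)-2-(3,4-dimethoxyphenyl)-5-methoxy-3-methyl-5-(prop-2-en-1-yl)-2,3-dihydro-1-benzofuran-6(5H)-one | C=CC[C@]1(OC)C=C2C(=CC1=O)O[C@@H](c1ccc(OC)c(OC)c1)[C@@H]2C | target

**Step count**
Total: 9 steps. Longest linear sequence: 8 steps (steps 2 to 9, from 4-iodo-1,2-dimethoxybenzene).

**Steps most likely to fail**

Step 5. Protonation may occur with poor face selectivity, the substrate may drain through the unproductive C3 cation and its o-quinone methide into dimers, or the product may racemise by acid-induced reopening at C2–O1 and loss of the C3 proton. The fallback sets out from 7. Asymmetric hydroboration with monoisopinocampheylborane (the antipode that delivers hydrogen to the required face of C3, with an extra equivalent to cover the phenol) places boron on the less substituted C2. Oxidation with trimethylamine N-oxide should then give 3-[(1R,2R)-1-(3,4-dimethoxyphenyl)-1-hydroxypropan-2-yl]-4-hydroxyphenyl benzoate F1. Catalytic p-TsOH in CH2Cl2 ionises the veratryl carbinol, and the phenol closes the ring to the thermodynamically preferred trans isomer with C3 untouched. This rejoins the route at 8.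

Step 8. Facial discrimination at the flat quinone carbonyl may be poor, or the Lewis acid may induce allyl migration with re-aromatisation or tautomerisation of the quinone through C3–H. The fallback sets out from 10. Indium-mediated Barbier allylation (In, allyl bromide, THF–H2O, rt), a strictly 1,2 process through a closed transition state that is known for quinones and 1,2-diones, should give 12 together with its C5 epimer, (2R,3R,5R)-2-(3,4-dimethoxyphenyl)-5-hydroxy-3-methyl-5-(prop-2-en-1-yl)-2,3-dihydro-1-benzofuran-6(5H)-one F2. The two diastereomers are separated by chromatography, and 12 continues with step 9.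

Step 7. Oxygen transfer may go to C4 instead of C6, or the vinylogous-ester quinone may be lost by hydrolytic opening at C7a during reaction or work-up. The fallback sets out from 9. Magnesium-mediated ortho-formylation (MgCl2, Et3N, paraformaldehyde, MeCN) at the unhindered C6 should give (2R,3R)-2-(3,4-dimethoxyphenyl)-5-hydroxy-3-methyl-2,3-dihydro-1-benzofuran-6-carbaldehyde F3. Dakin oxidation (sodium percarbonate, THF–H2O) converts it into (2R,3R)-2-(3,4-dimethoxyphenyl)-3-methyl-2,3-dihydro-1-benzofuran-5,6-diol F4. Dehydrogenation of this catechol with Ag2O (Et2O, Na2SO4) returns to the route at 10.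

**Further compounds**
F1 | step 5 | 3-[(1R,2R)-1-(3,4-dimethoxyphenyl)-1-hydroxypropan-2-yl]-4-hydroxyphenyl benzoate | O[C@@H](c1ccc(OC)c(OC)c1)[C@@H](c1cc(OC(=O)c2ccccc2)ccc1O)C
F2 | step 8 | (2R,3R,5R)-2-(3,4-dimethoxyphenyl)-5-hydroxy-3-methyl-5-(prop-2-en-1-yl)-2,3-dihydro-1-benzofuran-6(5H)-one | C=CC[C@@]1(O)C=C2C(=CC1=O)O[C@@H](c1ccc(OC)c(OC)c1)[C@@H]2C
F3 | step 7 | (2R,3R)-2-(3,4-dimethoxyphenyl)-5-hydroxy-3-methyl-2,3-dihydro-1-benzofuran-6-carbaldehyde | Oc1cc2c(cc1C=O)O[C@@H](c1ccc(OC)c(OC)c1)[C@@H]2C
F4 | step 7 | (2R,3R)-2-(3,4-dimethoxyphenyl)-3-methyl-2,3-dihydro-1-benzofuran-5,6-diol | Oc1cc2c(cc1O)O[C@@H](c1ccc(OC)c(OC)c1)[C@@H]2C
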